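**Plan** (chain atoms are numbered C1, benzylic, to C17, methyl)
- Retrosynthetic cuts, in order: the three acyl C–O bonds (one global deacylation); the C11–C12 σ-bond between the chain CH2 and the carbinol carbon; C11–I and the C8≡C9 alkyne (Appel, semihydrogenation); the aryl–C1 bond (B-alkyl Suzuki–Miyaura); C7–C8 (acetylide alkylation).
- Forward: no ring is formed. The benzene-1,3-diol ring is bought as 5-bromoresorcinol and carried as its bis-pivalate. The chain is joined C7–C8 first, then aryl–C1, then C11–C12, and all esters are removed in the last step.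
- Enabling feature: C12 is a dialkyl carbinol carbon whose two CH2 neighbours (C11, C13) differ only beyond the β-position, so a ketone reduction could hardly tell them apart. As its benzoate, the C12–O unit makes C12 a radical-stabilised, nickel-coordinating electrophilic centre, available in racemic form directly from the aldehyde oxidation level ((Z)-hex-3-enal plus benzoyl bromide).
- Stereochemistry: C12 (S) comes from catalyst control in a stereoconvergent nickel-catalysed alkyl–alkyl coupling of the racemic 1-bromoalkyl benzoate; 8Z from Lindlar reduction; 14Z is bought in with (Z)-hex-3-en-1-ol.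
- Helper groups: one benzoate (activating and directing) and two aryl pivalates, all released together by methoxide.

Key step: step 7

Assumption: the (S,S)-bis(oxazoline) ligand is taken to be the enantiomer that delivers the (S)-ester; if a model coupling shows the opposite sense, the (R,R)-ligand is used with no other change.

**Step 1**
Reactants: 1 5-bromobenzene-1,3-diol
Product: 2 5-bromo-1,3-phenylene bis(2,2-dimethylpropanoate)
Conditions: PivCl (2.4 equiv), Et3N (3 equiv), DMAP (5 mol %), CH2Cl2, 0 °C → rt
Reagents that add atoms: pivaloyl chloride, CC(C)(C)C(=O)Cl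
Why: DMAP-catalysed O-acylation of both phenols should be clean, and the pivalates are chosen because they should survive aqueous phosphate, hydrogenation, Appel conditions, zinc insertion and nickel catalysis yet fall to methoxide at the end.

**Step 2**
Reactants: 3 but-3-yn-1-ol; 4 7-bromohept-1-ene
Product: 5 undec-10-en-3-yn-1-ol
Conditions: n-BuLi (2.1 equiv), THF, −78 → 0 °C; then 4, DMPU, 0 °C → rt; H2O quench
Reagents that add atoms: none
Why: Alkylation of the C,O-dilithio derivative of a terminal alkynol: the acetylide carbon is far more nucleophilic than the lithium alkoxide in THF/DMPU, so SN2 displacement of the primary bromide should give the C-alkylated enyne.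

**Step 3**
Reactants: 5 undec-10-en-3-yn-1-ol; 2 5-bromo-1,3-phenylene bis(2,2-dimethylpropanoate)
Product: 7 5-(11-hydroxyundec-8-yn-1-yl)-1,3-phenylene bis(2,2-dimethylpropanoate), via bis(9-BBN) adduct 6 (not isolated)
Conditions: 9-BBN (2.2 equiv), THF, 0 °C → rt; then 2, Pd(dppf)Cl2 (5 mol %), aq K3PO4 (3 equiv), THF/DMF, rt → 45 °C
Reagents that add atoms: none
Why: Hydroboration/B-alkyl Suzuki–Miyaura coupling: 9-BBN first caps the hydroxyl as a borinate and then adds anti-Markovnikov to the terminal alkene much faster than to the internal alkyne, and the primary alkylborane should transfer to the arylpalladium bromide under phosphate activation.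

**Step 4**
Reactants: 7 5-(11-hydroxyundec-8-yn-1-yl)-1,3-phenylene bis(2,2-dimethylpropanoate)
Product: 8 5-[(8Z)-11-hydroxyundec-8-en-1-yl]-1,3-phenylene bis(2,2-dimethylpropanoate)
Conditions: H2 (1 atm), Lindlar catalyst, quinoline, EtOAc, rt, uptake monitored
Reagents that add atoms: none
Why: Lindlar semihydrogenation delivers both hydrogens to the same face of the alkyne on the poisoned palladium surface, which sets the 8Z olefin, and quinoline guards against over-reduction.

**Step 5**
Reactants: 8 5-[(8Z)-11-hydroxyundec-8-en-1-yl]-1,3-phenylene bis(2,2-dimethylpropanoate)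
Product: 9 5-[(8Z)-11-iodoundec-8-en-1-yl]-1,3-phenylene bis(2,2-dimethylpropanoate)
Conditions: I2, PPh3, imidazole, CH2Cl2, 0 °C → rt, dark
Reagents that add atoms: iodine, II
Why: Appel-type iodination converts the primary alcohol into the iodide by SN2 on the alkoxyphosphonium ion under near-neutral conditions that should leave the Z-olefin and the aryl esters untouched.

**Step 6**
Reactants: 10 (Z)-hex-3-en-1-ol
Product: 11 (Z)-hex-3-enal
Conditions: Dess–Martin periodinane (1.1 equiv), CH2Cl2, 0 °C → rt; cold aq NaHCO3/Na2S2O3 wash; used at once as a dried CH2Cl2 solution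
Reagents that add atoms: none
Why: Dess–Martin oxidation is mild enough to stop at the β,γ-unsaturated aldehyde without moving the Z double bond into conjugation, provided the volatile aldehyde is kept cold and used immediately.

**Step 7**
Reactants: 11 (Z)-hex-3-enal; 9 5-[(8Z)-11-iodoundec-8-en-1-yl]-1,3-phenylene bis(2,2-dimethylpropanoate)
Product: 14 5-[(8Z,12S,14Z)-12-(benzoyloxy)heptadeca-8,14-dien-1-yl]-1,3-phenylene bis(2,2-dimethylpropanoate), via racemic (3Z)-1-bromohex-3-en-1-yl benzoate 12 (not isolated), via homoallylic alkylzinc iodide 13 (not isolated)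
Conditions: (a) 11 (1.3 equiv), BzBr (1.3 equiv, freshly distilled), ZnBr2 (1 mol %), CH2Cl2, −20 °C, then exchange to THF; (b) 9, Zn dust (I2-activated), DMA, rt; (c) (a) + (b), NiBr2·glyme (10 mol %), (S,S)-Ph-BOX (12 mol %), THF/DMA, −10 °C
Reagents that add atoms: benzoyl bromide, O=C(Br)c1ccccc1
Why: A ligated Ni(I) species abstracts bromine from either enantiomer of 12 to give one planar α-benzoyloxyalkyl radical at C12, the primary alkylzinc 13 transmetalates to the chiral Ni(II) centre, the radical is captured to give a Ni(III) dialkyl, and reductive elimination forms the C11–C12 bond. The closest known reaction types are the nickel/bis(oxazoline)-catalysed enantioconvergent alkyl–alkyl couplings of racemic 1-bromoalkyl esters made in situ from an aldehyde and an acyl bromide, and the enantioconvergent Negishi couplings of racemic α-heteroatom-substituted alkyl halides with primary alkylzinc halides. No ring is closed. The new stereocentre C12 is set by the chiral ligand (catalyst control): the benzoate carbonyl binds nickel, so the catalyst distinguishes the O-substituent from the two alkyl arms instead of having to tell the nearly identical C11 and C13 chains apart, and both enantiomers of 12 converge on the (S)-ester through the common radical. The step needs cross-coupling to beat β-hydride elimination and homocoupling, which the nitrogen ligand and the low temperature should secure, and it needs both Z-olefins to survive, which is expected because no nickel hydride is formed and radical capture by nickel should outrun the reversible 3-exo cyclisation of the homoallylic radical. The aryl pivalates should be inert to nickel under these phosphine-free conditions and to the mild organozinc.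

**Step 8**
Reactants: 14 5-[(8Z,12S,14Z)-12-(benzoyloxy)heptadeca-8,14-dien-1-yl]-1,3-phenylene bis(2,2-dimethylpropanoate)
Product: 15 5-[(8Z,12S,14Z)-12-hydroxyheptadeca-8,14-dien-1-yl]benzene-1,3-diol
Conditions: NaOMe (4 equiv), degassed MeOH/THF, rt → 40 °C, Ar; AcOH quench
Reagents that add atoms: none
Why: Methoxide transesterification (Zemplén-type) cleaves the secondary benzoate and both aryl pivalates by acyl–oxygen fission, so C12 keeps its S configuration and both Z-olefins are untouched, while degassing protects the electron-rich resorcinol from air oxidation.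

**Compound list**
1 | 5-bromobenzene-1,3-diol | Oc1cc(O)cc(Br)c1 | starting material
2 | 5-bromo-1,3-phenylene bis(2,2-dimethylpropanoate) | CC(C)(C)C(=O)Oc1cc(Br)cc(OC(=O)C(C)(C)C)c1 | intermediate
3 | but-3-yn-1-ol | C#CCCO | starting material
4 | 7-bromohept-1-ene | C=CCCCCCBr | starting material
5 | undec-10-en-3-yn-1-ol | C=CCCCCCC#CCCO | intermediate
6 | 9-[11-(9-borabicyclo[3.3.1]nonan-9-yloxy)undec-8-yn-1-yl]-9-borabicyclo[3.3.1]nonane (bis(9-BBN) adduct of 5) | B1(C2CCCC1CCC2)CCCCCCCC#CCCOB1C2CCCC1CCC2 | intermediate
7 | 5-(11-hydroxyundec-8-yn-1-yl)-1,3-phenylene bis(2,2-dimethylpropanoate) | OCCC#CCCCCCCCc1cc(OC(=O)C(C)(C)C)cc(OC(=O)C(C)(C)C)c1 | intermediate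
8 | 5-[(8Z)-11-hydroxyundec-8-en-1-yl]-1,3-phenylene bis(2,2-dimethylpropanoate) | OCC/C=C\CCCCCCCc1cc(OC(=O)C(C)(C)C)cc(OC(=O)C(C)(C)C)c1 | intermediate
9 | 5-[(8Z)-11-iodoundec-8-en-1-yl]-1,3-phenylene bis(2,2-dimethylpropanoate) | ICC/C=C\CCCCCCCc1cc(OC(=O)C(C)(C)C)cc(OC(=O)C(C)(C)C)c1 | intermediate
10 | (Z)-hex-3-en-1-ol | CC/C=C\CCO | starting material
11 | (Z)-hex-3-enal | CC/C=C\CC=O | intermediate
12 | racemic (3Z)-1-bromohex-3-en-1-yl benzoate | CC/C=C\CC(Br)OC(=O)c1ccccc1 | intermediate
13 | [(3Z)-11-[3,5-bis(2,2-dimethylpropanoyloxy)phenyl]undec-3-en-1-yl]zinc iodide | I[Zn]CC/C=C\CCCCCCCc1cc(OC(=O)C(C)(C)C)cc(OC(=O)C(C)(C)C)c1 | intermediate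
14 | 5-[(8Z,12S,14Z)-12-(benzoyloxy)heptadeca-8,14-dien-1-yl]-1,3-phenylene bis(2,2-dimethylpropanoate) | CC/C=C\C[C@@H](OC(=O)c1ccccc1)CC/C=C\CCCCCCCc1cc(OC(=O)C(C)(C)C)cc(OC(=O)C(C)(C)C)c1 | intermediate
15 | 5-[(8Z,12S,14Z)-12-hydroxyheptadeca-8,14-dien-1-yl]benzene-1,3-diol | CC/C=C\C[C@@H](O)CC/C=C\CCCCCCCc1cc(O)cc(O)c1 | target

**Totals**
Total step count: 8. Longest linear sequence: 6 steps (steps 2, 3, 4, 5, 7, 8).

**Steps most likely to fail**

Step 7. The 1-bromoalkyl benzoate may lose HBr toward a conjugated dienyl benzoate, or its β,γ-olefin may migrate, before nickel engages it. Facial selectivity at C12 may also be insufficient, and reversible radical cyclisation may erode the 14Z geometry. The fallback sets out from 13 and 11 and comes back to the route at 15. The zinc iodide 13 would be treated with Me3SiCH2Li at −78 °C to give the mixed diorganozinc [(3Z)-11-[3,5-bis(2,2-dimethylpropanoyloxy)phenyl]undec-3-en-1-yl](trimethylsilylmethyl)zinc F1, whose trimethylsilylmethyl group does not transfer. Catalytic asymmetric 1,2-addition of F1 to aldehyde 11 with Ti(OiPr)4 and trans-1,2-bis(trifluoromethanesulfonamido)cyclohexane (toluene, −20 °C) forms the same C11–C12 bond by a polar, non-radical path. The (1R,2R) ligand is expected to give the S carbinol, by analogy with simple aldehydes in which the aldehyde substituent outranks the transferred group. This should give 5-[(8Z,12S,14Z)-12-hydroxyheptadeca-8,14-dien-1-yl]-1,3-phenylene bis(2,2-dimethylpropanoate) F2. Methoxide in methanol, as in step 8, would then give 15.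

Step 3. 9-BBN may also add to the internal alkyne or be consumed unevenly by the free hydroxyl, and aqueous phosphate may hydrolyse the aryl pivalates. The fallback sets out from 2 and comes back at 8; it replaces steps 2 to 4, so 3, 4 and 5 are not needed. Sonogashira coupling of 2 with commercial oct-7-yn-1-ol (Pd(PPh3)2Cl2, CuI, Et3N, 60 °C) would give 5-(8-hydroxyoct-1-yn-1-yl)-1,3-phenylene bis(2,2-dimethylpropanoate) F3. Full hydrogenation (H2, Pd/C, EtOAc) would give 5-(8-hydroxyoctyl)-1,3-phenylene bis(2,2-dimethylpropanoate) F4. Dess–Martin oxidation would give 5-(8-oxooctyl)-1,3-phenylene bis(2,2-dimethylpropanoate) F5. A salt-free Z-selective Wittig reaction with the ylide from [3-(tert-butyldimethylsilyloxy)propyl]triphenylphosphonium bromide (NaHMDS, THF, −78 °C) would give 5-[(8Z)-11-(tert-butyldimethylsilyloxy)undec-8-en-1-yl]-1,3-phenylene bis(2,2-dimethylpropanoate) F6. HF·pyridine in THF would remove the silyl ether and return 8.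

Step 6. The Z-β,γ double bond may slip into conjugation during oxidation or work-up, and the volatile aldehyde may be lost on concentration. The fallback does not start from a numbered compound: it sets out from purchased (Z)-1,1-diethoxyhex-3-ene F7, used in place of 10, and comes back at 11. The acetal would be hydrolysed on wet silica gel with oxalic acid in CH2Cl2 at 0 °C. The filtered and dried solution of 11 would go directly into step 7(a), so the aldehyde is never concentrated or exposed to an oxidant.

**Further compounds**
F1 | step 7 | [(3Z)-11-[3,5-bis(2,2-dimethylpropanoyloxy)phenyl]undec-3-en-1-yl](trimethylsilylmethyl)zinc | C[Si](C)(C)C[Zn]CC/C=C\CCCCCCCc1cc(OC(=O)C(C)(C)C)cc(OC(=O)C(C)(C)C)c1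
F2 | step 7 | 5-[(8Z,12S,14Z)-12-hydroxyheptadeca-8,14-dien-1-yl]-1,3-phenylene bis(2,2-dimethylpropanoate) | CC/C=C\C[C@@H](O)CC/C=C\CCCCCCCc1cc(OC(=O)C(C)(C)C)cc(OC(=O)C(C)(C)C)c1
F3 | step 3 | 5-(8-hydroxyoct-1-yn-1-yl)-1,3-phenylene bis(2,2-dimethylpropanoate) | OCCCCCCC#Cc1cc(OC(=O)C(C)(C)C)cc(OC(=O)C(C)(C)C)c1
F4 | step 3 | 5-(8-hydroxyoctyl)-1,3-phenylene bis(2,2-dimethylpropanoate) | OCCCCCCCCc1cc(OC(=O)C(C)(C)C)cc(OC(=O)C(C)(C)C)c1
F5 | step 3 | 5-(8-oxooctyl)-1,3-phenylene bis(2,2-dimethylpropanoate) | O=CCCCCCCCc1cc(OC(=O)C(C)(C)C)cc(OC(=O)C(C)(C)C)c1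
F6 | step 3 | 5-[(8Z)-11-(tert-butyldimethylsilyloxy)undec-8-en-1-yl]-1,3-phenylene bis(2,2-dimethylpropanoate) | CC(C)(C)[Si](C)(C)OCC/C=C\CCCCCCCc1cc(OC(=O)C(C)(C)C)cc(OC(=O)C(C)(C)C)c1
F7 | step 6 | (Z)-1,1-diethoxyhex-3-ene | CC/C=C\CC(OCC)OCC
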